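**Plan**

- Retrosynthetic cuts, in order: the S–O bond of the sulfate; C6–H of ring B back to C6–CO2H; the lactone C(=O)–O bond from that carboxyl to the C1 oxygen of ring A; the C2(A)–O diaryl ether bond (key step); the aryl ester bond; the C2(B)–O–C1(C) ether bond; the three C–Br bonds of ring B.
- Forward: the ring B catechol ester is tribrominated, O-arylated with ring C through an iodonium salt, saponified and esterified with the ring A fluorophenol. The only ring formed, a seven-membered dioxepinone, then closes by intramolecular SNAr. Lactone opening, protodecarboxylation and sulfation finish the route.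
- Enabling feature: the single hydrogen of ring B (C6) is ortho to C1, which carries the ether oxygen to ring A, and the sulfated oxygen on C1 of ring A is ortho to the ether carbon C2. One carbonyl carbon from C6 of ring B to the C1 oxygen of ring A therefore spans the A–O–B ether as a depsidone and leaves later as CO2.
- Stereochemistry: the target has no stereocentre and no stereogenic double bond, so nothing has to be set.

Key step: step 7

Assumption: the target is taken as the free aryl hydrogen sulfate as drawn; it is liberated from its pyridinium salt by cold cation exchange, and a neutral salt would be the form for storage.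

**Route**

Step 1
Reactants: 1 2,4-dibromo-1-fluorobenzene
Product: 3 3,5-dibromo-2-fluorophenol, via pinacol boronate 2 (not isolated)
Conditions: [Ir(OMe)(cod)]2 (1.5 mol %), 4,4'-di-tert-butyl-2,2'-bipyridine (3 mol %), B2pin2, THF, 60 °C; then KHSO5 (as the triple salt 2KHSO5·KHSO4·K2SO4), acetone/H2O, 0 °C to rt
Reagents that add atoms: potassium peroxymonosulfate, [K+].[O-]S(=O)(=O)OO; bis(pinacolato)diboron, CC1(C)OB(OC1(C)C)B1OC(C)(C)C(C)(C)O1 (boron retained only in 2)
Why: Iridium-catalysed aromatic C–H borylation is sterically governed and should go only to C6, the one C–H not next to a bromine (C3 lies between two bromines, C5 beside one, and an ortho fluorine is tolerated), and oxidation of the aryl boronate gives the phenol at the same carbon.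

Step 2
Reactants: 4 2,4-dibromo-1-iodobenzene
Product: 6 (2,4-dibromophenyl)(2,4,6-trimethoxyphenyl)iodonium tosylate, via hydroxytosyloxyiodoarene 5 (not isolated)
Conditions: mCPBA, TsOH·H2O, MeCN, 77 °C; then 1,3,5-trimethoxybenzene, 77 °C; precipitation with Et2O
Reagents that add atoms: 1,3,5-trimethoxybenzene, COc1cc(OC)cc(OC)c1; p-toluenesulfonic acid, Cc1ccc(S(=O)(=O)O)cc1; mCPBA, OOC(=O)c1cccc(Cl)c1 (oxygen retained only in 5)
Why: Peracid oxidation of the aryl iodide in the presence of TsOH gives the trivalent-iodine tosylate, which the very electron-rich trimethoxybenzene attacks at iodine in an electrophilic aromatic substitution, the established one-pot synthesis of unsymmetrical diaryliodonium salts.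

Step 3
Reactants: 7 methyl 2,3-dihydroxybenzoate
Product: 8 methyl 4,5,6-tribromo-2,3-dihydroxybenzoate
Conditions: Br2 (3.5 equiv), AcOH, rt to 60 °C; aq. NaHSO3 quench
Reagents that add atoms: bromine, BrBr
Why: Electrophilic aromatic bromination: C4 and C6 are ortho and para to the 3-hydroxyl and C5 is para to the 2-hydroxyl, so exhaustive bromination fills all three open positions without ambiguity, and the methyl ester prevents ipso bromodecarboxylation.

Step 4
Reactants: 8 methyl 4,5,6-tribromo-2,3-dihydroxybenzoate; 6 (2,4-dibromophenyl)(2,4,6-trimethoxyphenyl)iodonium tosylate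
Product: 9 methyl 4,5,6-tribromo-3-(2,4-dibromophenoxy)-2-hydroxybenzoate
Conditions: t-BuOK (1.0 equiv), THF, 0 °C; then 6 (1.05 equiv), 40 °C
Reagents that add atoms: none
Why: Metal-free O-arylation with a diaryliodonium salt (ligand exchange at trivalent iodine, then ligand coupling): one equivalent of base should deprotonate the more acidic 3-hydroxyl (ortho and para bromines) while the 2-hydroxyl stays hydrogen-bonded to the ester, and the electron-rich trimethoxyphenyl group is the non-transferred ligand, so the 2,4-dibromophenyl group is delivered to O3.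

Step 5
Reactants: 9 methyl 4,5,6-tribromo-3-(2,4-dibromophenoxy)-2-hydroxybenzoate
Product: 10 4,5,6-tribromo-3-(2,4-dibromophenoxy)-2-hydroxybenzoic acid
Conditions: NaOH (6 equiv), MeOH/H2O, 70 °C; then 1 M HCl
Reagents that add atoms: sodium hydroxide, [Na+].[OH-]
Why: Saponification of a salicylate methyl ester; the aryl bromides and the diaryl ether are inert to aqueous hydroxide at this temperature, and the doubly ortho-substituted carbonyl only calls for heating.

Step 6
Reactants: 10 4,5,6-tribromo-3-(2,4-dibromophenoxy)-2-hydroxybenzoic acid; 3 3,5-dibromo-2-fluorophenol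
Product: 12 3,5-dibromo-2-fluorophenyl 4,5,6-tribromo-3-(2,4-dibromophenoxy)-2-hydroxybenzoate, via acid chloride 11 (not isolated)
Conditions: SOCl2, DMF (cat.), toluene, 70 °C; evaporate; then 3, pyridine, DMAP (cat.), CH2Cl2, 0 °C to rt
Reagents that add atoms: thionyl chloride, O=S(Cl)Cl (chlorine retained only in 11)
Why: Acid chloride formation and pyridine-mediated acylation of a phenol, as in the classical preparation of aryl salicylates from unprotected salicyloyl chlorides; the unhindered, acidic ring A phenol should be acylated far faster than the hydrogen-bonded 2-hydroxyl wedged between the aryloxy group and the carbonyl.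

Step 7
Reactants: 12 3,5-dibromo-2-fluorophenyl 4,5,6-tribromo-3-(2,4-dibromophenoxy)-2-hydroxybenzoate
Product: 13 1,2,3,6,8-pentabromo-4-(2,4-dibromophenoxy)-11H-dibenzo[b,e][1,4]dioxepin-11-one
Conditions: Cs2CO3 (1.5 equiv), 4 Å molecular sieves, DMSO (0.02 M), 90 °C
Reagents that add atoms: none
Why: Cs2CO3 turns the salicylate hydroxyl of 12 into a caesium phenoxide that adds to the fluorine-bearing C2 of ring A, and the Meisenheimer adduct, whose charge sits on C1, C3 and C5 where the acyloxy group and the two bromines take it up, expels fluoride (intramolecular SNAr). The closest known reactions are base-mediated diaryl ether formation from bromofluoroarenes and the closure of 2-halophenyl salicylates to depsidones. The dioxepinone ring closes in a 7-exo-trig addition-elimination once the ester adopts the s-cis geometry that places the phenoxide over C2 of ring A. No stereocentre arises. The step needs attack at C2 of ring A to outrun ipso attack at the ester-bearing C1 (Smiles shift), an O-to-O Smiles shift of ring C and bromide displacement; fluoride as the only good nucleofuge, on the only carbon with ortho and para bromines, should secure this. The doubly ortho-substituted carbonyl, the dry medium and high dilution hold back acyl transfer between molecules.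

Step 8
Reactants: 13 1,2,3,6,8-pentabromo-4-(2,4-dibromophenoxy)-11H-dibenzo[b,e][1,4]dioxepin-11-one
Product: 14 2,3,4-tribromo-6-(2,4-dibromo-6-hydroxyphenoxy)-5-(2,4-dibromophenoxy)benzoic acid
Conditions: LiOH (4 equiv), THF/H2O, rt to 40 °C; then 1 M HCl, 0 °C
Reagents that add atoms: lithium hydroxide, [Li+].[OH-]
Why: Saponification of an aryl ester lactone, a ring opening well known for depsidones: hydroxide adds to the seven-membered lactone carbonyl and the ring A phenoxide leaves, and the mild temperature gives that phenoxide no chance of aryl migration.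

Step 9
Reactants: 14 2,3,4-tribromo-6-(2,4-dibromo-6-hydroxyphenoxy)-5-(2,4-dibromophenoxy)benzoic acid
Product: 15 3,5-dibromo-2-[3,4,5-tribromo-2-(2,4-dibromophenoxy)phenoxy]phenol (bromoiesol A)
Conditions: Ag2CO3 (10 mol %), AcOH (5 mol %), DMSO, 120 °C
Reagents that add atoms: none
Why: Silver-catalysed protodecarboxylation: the silver carboxylate flanked by an ortho bromine and an ortho aryloxy group loses CO2 to an aryl–silver species that the substrate acid protonates, a process that is fastest for doubly ortho-substituted benzoic acids and tolerates aryl bromides, while the acidic medium keeps the phenol protonated.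

Step 10
Reactants: 15 3,5-dibromo-2-[3,4,5-tribromo-2-(2,4-dibromophenoxy)phenoxy]phenol
Product: 17 3,5-dibromo-2-[3,4,5-tribromo-2-(2,4-dibromophenoxy)phenoxy]phenyl hydrogen sulfate (bromoiesol A sulfate), via pyridinium aryl sulfate 16 (not isolated)
Conditions: SO3·pyridine (4 equiv), pyridine, 50 °C; evaporate; Dowex 50W (H+ form), MeOH/H2O, 0 °C
Reagents that add atoms: sulfur trioxide–pyridine complex, O=S(=O)([O-])[n+]1ccccc1
Why: O-Sulfation of a phenol with the SO3·pyridine complex gives the pyridinium aryl sulfate, and cold cation exchange replaces pyridinium by a proton before the sulfate monoester can hydrolyse.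

**Compound list**

1 | 2,4-dibromo-1-fluorobenzene | Fc1ccc(Br)cc1Br | starting material
2 | 2-(3,5-dibromo-2-fluorophenyl)-4,4,5,5-tetramethyl-1,3,2-dioxaborolane | CC1(C)OB(c2cc(Br)cc(Br)c2F)OC1(C)C | intermediate
3 | 3,5-dibromo-2-fluorophenol | Oc1cc(Br)cc(Br)c1F | intermediate
4 | 2,4-dibromo-1-iodobenzene | Brc1ccc(I)c(Br)c1 | starting material
5 | 2,4-dibromo-1-[hydroxy(tosyloxy)iodo]benzene | Cc1ccc(S(=O)(=O)OI(O)c2ccc(Br)cc2Br)cc1 | intermediate
6 | (2,4-dibromophenyl)(2,4,6-trimethoxyphenyl)iodonium tosylate | COc1cc(OC)c([I+]c2ccc(Br)cc2Br)c(OC)c1.Cc1ccc(S(=O)(=O)[O-])cc1 | intermediate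
7 | methyl 2,3-dihydroxybenzoate | COC(=O)c1cccc(O)c1O | starting material
8 | methyl 4,5,6-tribromo-2,3-dihydroxybenzoate | COC(=O)c1c(O)c(O)c(Br)c(Br)c1Br | intermediate
9 | methyl 4,5,6-tribromo-3-(2,4-dibromophenoxy)-2-hydroxybenzoate | COC(=O)c1c(O)c(Oc2ccc(Br)cc2Br)c(Br)c(Br)c1Br | intermediate
10 | 4,5,6-tribromo-3-(2,4-dibromophenoxy)-2-hydroxybenzoic acid | OC(=O)c1c(O)c(Oc2ccc(Br)cc2Br)c(Br)c(Br)c1Br | intermediate
11 | 4,5,6-tribromo-3-(2,4-dibromophenoxy)-2-hydroxybenzoyl chloride | O=C(Cl)c1c(O)c(Oc2ccc(Br)cc2Br)c(Br)c(Br)c1Br | intermediate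
12 | 3,5-dibromo-2-fluorophenyl 4,5,6-tribromo-3-(2,4-dibromophenoxy)-2-hydroxybenzoate | O=C(Oc1cc(Br)cc(Br)c1F)c1c(O)c(Oc2ccc(Br)cc2Br)c(Br)c(Br)c1Br | intermediate
13 | 1,2,3,6,8-pentabromo-4-(2,4-dibromophenoxy)-11H-dibenzo[b,e][1,4]dioxepin-11-one | O=C1Oc2cc(Br)cc(Br)c2Oc2c1c(Br)c(Br)c(Br)c2Oc1ccc(Br)cc1Br | intermediate
14 | 2,3,4-tribromo-6-(2,4-dibromo-6-hydroxyphenoxy)-5-(2,4-dibromophenoxy)benzoic acid | OC(=O)c1c(Br)c(Br)c(Br)c(Oc2ccc(Br)cc2Br)c1Oc1c(O)cc(Br)cc1Br | intermediate
15 | 3,5-dibromo-2-[3,4,5-tribromo-2-(2,4-dibromophenoxy)phenoxy]phenol | Oc1cc(Br)cc(Br)c1Oc1cc(Br)c(Br)c(Br)c1Oc1ccc(Br)cc1Br | intermediate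
16 | pyridinium 3,5-dibromo-2-[3,4,5-tribromo-2-(2,4-dibromophenoxy)phenoxy]phenyl sulfate | [O-]S(=O)(=O)Oc1cc(Br)cc(Br)c1Oc1cc(Br)c(Br)c(Br)c1Oc1ccc(Br)cc1Br.c1cc[nH+]cc1 | intermediate
17 | 3,5-dibromo-2-[3,4,5-tribromo-2-(2,4-dibromophenoxy)phenoxy]phenyl hydrogen sulfate (bromoiesol A sulfate) | O=S(=O)(O)Oc1cc(Br)cc(Br)c1Oc1cc(Br)c(Br)c(Br)c1Oc1ccc(Br)cc1Br | target

**Step count**

Total steps: 10. Longest linear sequence: 8 steps (steps 3 to 10 from 7; equally steps 2 and 4 to 10 from 4).

**Steps most likely to fail**

1. Step 7. The hindered, weakly nucleophilic salicylate phenoxide may add to a fluoroarene activated only by halogens and an acyloxy group more slowly than the aryl ester undergoes acyl transfer or ring C migrates by a Smiles shift. The fallback closes the same C2(A)–O bond with copper on the iodo analogue; it sets out from acid 10 (through acid chloride 11) and comes back at depsidone 13. Commercial 2,4-dibromo-6-methoxyaniline would be diazotised (NaNO2, H2SO4, AcOH, 0 °C) to 2,4-dibromo-6-methoxybenzenediazonium hydrogensulfate F1, which KI converts into 3,5-dibromo-2-iodoanisole F2 (Sandmeyer-type iodination). BBr3 in CH2Cl2 gives 3,5-dibromo-2-iodophenol F3. Acylation of F3 with 11 under the conditions of step 6 gives 3,5-dibromo-2-iodophenyl 4,5,6-tribromo-3-(2,4-dibromophenoxy)-2-hydroxybenzoate F4. CuI (10 mol %), N,N-dimethylglycine and Cs2CO3 in dioxane at 90 °C should then close the ring by an intramolecular Ullmann ether synthesis, monovalent copper inserting into the C–I bond ahead of any C–Br bond, to give 13.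

2. Step 4. Electron transfer from the catechol monoanion to trivalent iodine (quinone formation), aryl transfer to the 2-oxygen or transfer of the wrong aryl ligand may compete with ligand coupling at O3. The fallback replaces the iodonium salt by SNAr on a nitro-activated fluoroarene followed by exchange of nitro for bromine; it sets out from 8 and comes back at 9. Compound 8 with K2CO3 (1 equiv) and 2-bromo-1-fluoro-4-nitrobenzene in DMF at 60 °C should give methyl 4,5,6-tribromo-3-(2-bromo-4-nitrophenoxy)-2-hydroxybenzoate F5. Iron powder and NH4Cl in EtOH/H2O at 70 °C reduce the nitro group without touching C–Br to give methyl 3-(4-amino-2-bromophenoxy)-4,5,6-tribromo-2-hydroxybenzoate F6. NaNO2 and aqueous HBr in MeCN at 0 °C give the 3-bromo-4-aryloxybenzenediazonium bromide F7, which CuBr at 60 °C converts into 9 (Sandmeyer reaction).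

3. Step 9. At 120 °C the ring A phenol, as its silver phenoxide, may attack ring B (O-to-O Smiles migration, or dioxin closure with loss of 2,4-dibromophenoxide), or the aryl–silver intermediate may be protonated too slowly. The fallback masks the phenol before CO2 is removed; it sets out from 14 and comes back at 15. Ac2O in pyridine at rt, with an aqueous work-up that cleaves the mixed anhydride, gives 6-(2-acetoxy-4,6-dibromophenoxy)-2,3,4-tribromo-5-(2,4-dibromophenoxy)benzoic acid F8. The silver conditions of step 9 then give 3,5-dibromo-2-[3,4,5-tribromo-2-(2,4-dibromophenoxy)phenoxy]phenyl acetate F9, and K2CO3 in MeOH at 0 °C releases 15.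

**Further compounds**

F1 | step 7 | 2,4-dibromo-6-methoxybenzenediazonium hydrogensulfate | COc1cc(Br)cc(Br)c1[N+]#N.OS(=O)(=O)[O-]
F2 | step 7 | 3,5-dibromo-2-iodoanisole | COc1cc(Br)cc(Br)c1I
F3 | step 7 | 3,5-dibromo-2-iodophenol | Oc1cc(Br)cc(Br)c1I
F4 | step 7 | 3,5-dibromo-2-iodophenyl 4,5,6-tribromo-3-(2,4-dibromophenoxy)-2-hydroxybenzoate | O=C(Oc1cc(Br)cc(Br)c1I)c1c(O)c(Oc2ccc(Br)cc2Br)c(Br)c(Br)c1Br
F5 | step 4 | methyl 4,5,6-tribromo-3-(2-bromo-4-nitrophenoxy)-2-hydroxybenzoate | COC(=O)c1c(O)c(Oc2ccc([N+](=O)[O-])cc2Br)c(Br)c(Br)c1Br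
F6 | step 4 | methyl 3-(4-amino-2-bromophenoxy)-4,5,6-tribromo-2-hydroxybenzoate | COC(=O)c1c(O)c(Oc2ccc(N)cc2Br)c(Br)c(Br)c1Br
F7 | step 4 | 3-bromo-4-[4,5,6-tribromo-2-hydroxy-3-(methoxycarbonyl)phenoxy]benzenediazonium bromide | COC(=O)c1c(O)c(Oc2ccc([N+]#N)cc2Br)c(Br)c(Br)c1Br.[Br-]
F8 | step 9 | 6-(2-acetoxy-4,6-dibromophenoxy)-2,3,4-tribromo-5-(2,4-dibromophenoxy)benzoic acid | CC(=O)Oc1cc(Br)cc(Br)c1Oc1c(C(=O)O)c(Br)c(Br)c(Br)c1Oc1ccc(Br)cc1Br
F9 | step 9 | 3,5-dibromo-2-[3,4,5-tribromo-2-(2,4-dibromophenoxy)phenoxy]phenyl acetate | CC(=O)Oc1cc(Br)cc(Br)c1Oc1cc(Br)c(Br)c(Br)c1Oc1ccc(Br)cc1Br
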